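Locants used throughout: decalin carbons C1–C8a (C2 and C7 carry the methylidene groups, C3 the side chain, C4 the gem-dimethyl group, C4a/C8a are the ring-fusion carbons); side chain C1′ (CO2H) to C8′ (bonded to C3), with the 1,2-dioxane spanning C3′–C6′.

## Analysis of the target

The target is a C24 norsesterterpene peroxide: a cis-fused decalin without angular substituents, whose ring B (C1–C4, C4a, C8a) holds the quaternary C4 between C3 and C4a, joined through C8′–C7′ to a 3,6,6-trisubstituted 1,2-dioxane that carries a propanoic acid. There are six stereocentres in two blocks that cannot talk to each other across the C7′–C8′ ethylene: C3 (R), C4a (S), C8a (S) in the decalin and C2′ (R), C3′ (R), C6′ (S) in the peroxide. In ring B the hydrogens at C3, C4a and C8a are all on one face and bracket C4. In the dioxane the C3′ substituent and the C7′ chain are trans (diequatorial, C6′ methyl axial), and C2′-Me/C3′-O are anti. The ring-B triad is a trap: either chair–chair form of this cis-decalin has a syn-axial contact (axial C4 methyl against C8, or the side chain against C5) that the C3 epimer avoids, so C3 must be set kinetically and must not sit next to an enolisable C2 carbonyl under equilibrating conditions. The O–O bond excludes dissolving metals, hydrogenation, low-valent metals and strong base (E1cb at C2′/C3′), and the two exocyclic 1,1-disubstituted alkenes compete with any side-chain alkene for electrophiles or radical hydroperoxidation. C6′ is a tertiary peroxide carbon whose two CH2 arms are almost equal in size, so it cannot be set reliably by a ring-closure preference. The feature that invites the key move is ring B itself: the all-cis C3-H/C4a-H/C8a-H pattern around quaternary C4 is exactly the endo adduct of an (E,E)-2-oxy-diene (C3=C2–C1=C8a) with a β,β-dimethyl enal (C4=C4a–C5).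

## Retrosynthetic reasoning

**End game (30 ← 29 ← 27 ← 26).** The acid 30 comes from ester 29. The C2 methylidene is made last from ketone 27 by a non-enolising Peterson sequence through 28. Ketone 27 is only unmasked from silyl enol ether 26 one step earlier, so C3 never sits beside a free carbonyl in base.

**Ring A (26 ← 24 ← 23).** The C6–C7 bond is cut (intramolecular B-alkyl coupling through borane 25) and C5=C6 is traced to methylenation of aldehyde 23. This creates the C7 methylidene during ring closure and brings C5 to the CH2 level without a deoxygenation. The cis fusion is simply inherited from cis substituents on C4a and C8a.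

**Key disconnection (23 ← 21 + 22).** Both C3–C4 and C4a–C8a are cut. Forward, an endo [4+2] between diene 21 and enal 22 must build ring B, the quaternary C4 and the C3/C4a/C8a triad in one event, under catalyst control of the absolute sense. The cut is placed here because no later step can correct C3.

**Union of the halves (21 ← 20 ← 17 + 19; 17 ← 15 ← 13 + 14).** C8a=C1 is cut by a phosphonate olefination and C8′–C3 by β-keto ester alkylation with iodide 13. At this stage C3 is still an achiral methylene, so the only sp3–sp3 bond between the two stereochemical blocks is made without any stereochemical cost. Aldehyde 19 comes from alcohol 18.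

**Dioxane (13 ← 12 ← 11 ← 9).** O–C3′ is cut (intramolecular displacement of a sulfonate, inversion) and O–C6′ is cut (perhydrolysis of an oxetane at its tertiary carbon, inversion, through 10). Both peroxide C–O bonds are thus formed by stereospecific substitution. The oxetane opening also releases the C8′ hydroxyl that becomes the handle for the union. C1′ arises by oxidative cleavage of the vinyl group of 11 while it is the only alkene present.

**C2′/C3′ (9 ← 8 ← 6 + 7).** The C2′–C3′ bond is cut by a catalytic asymmetric (Z)-crotylboration of aldehyde 6 with boronate 7, giving the syn pair that inversion at C3′ turns into the required anti pair.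

**Tertiary centre (6 ← 5 ← 3 ← 2 ← 1).** Oxetane 5 comes from 1,3-diol 3 (via 4), which comes from epoxy alcohol 2 and geraniol 1. The asymmetric epoxidation fixes C6′; its configuration is then inverted once, in the perhydrolysis.

## Alternatives that were turned down

**Alternative 1:** (textbook) Build the decalin first and form the dioxane last. The disconnection is O–C6′ and O–C3′ on diketone A1, which carries a 1,1-disubstituted side-chain alkene and an (E)-enoate. The forward key step is radical hydroperoxysilylation (Mukaiyama–Isayama) of the side-chain alkene, then base-mediated oxa-Michael closure, then double methylenation. It was turned down for three reasons. C6′ would be formed by trapping a planar tertiary radical, so there is no control. C3′ and C2′ would come from a reversible conjugate addition and an enolate protonation with only a methyl/CH2 difference at C6′ to guide them. The hydroperoxidation cannot tell the side-chain alkene from ring methylidenes, so A1 must carry a C2 ketone next to the thermodynamically disfavoured C3 centre through basic steps, and the synthesis ends with a double Wittig reaction on a peroxide.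

**Alternative 2:** Cationic bicyclisation of an acyclic precursor. The disconnection is C4a–C8a and C3–C4 of ketone A3, from trienone A2 (enone initiator, prenyl-type central alkene, allylsilane terminator). The forward key step is a Lewis-acid cascade that would form both rings, C4 and the C2 methylidene at once. It was turned down on mechanistic grounds. An (E)-enone folding through a chair places both new ring-A substituents equatorial, which is the trans-decalin. The cis fusion needs the 2-propyl cation axial. C3 is only correct from the ring-B chair that carries the syn-axial C4-methyl/C8 contact, so the lower transition state leads to the C3 epimer. The absolute sense would also be uncontrolled.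

**Alternative 3:** Internally activated intramolecular Diels–Alder. The disconnection is the same two bonds as in the chosen route, but with ring A as the tether: triene A4 (C5 ketone activating the dienophile) would give bicycle A5. It was turned down because 1,7,9-decatrien-3-ones give cis/trans mixtures and offer no handle for absolute control. The C5 carbonyl would have to be removed reductively in the presence of the O–O bond. In A4, C6 is a doubly activated methylene beside a β,γ-unsaturated ketone and would isomerise. No step is saved against the intermolecular version.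

Key step: step 15

Assumption: (R)-TRIP (step 5) is taken to expose the aldehyde Re face, as in the accepted model for this catalyst class; if the sense is the reverse, the antipodal catalyst is used. The enantiomer of the oxazaborolidinium salt (step 15) is chosen so that the enal Cα-Si face is exposed.

## Route

Step 1
Reactants: 1 geraniol
Product: 2 [(2S,3S)-3-methyl-3-(4-methylpent-3-en-1-yl)oxiran-2-yl]methanol
Conditions: Ti(Oi-Pr)4 (5 mol%), L-(+)-diethyl tartrate (7 mol%), t-BuOOH, 4 Å MS, CH2Cl2, −20 °C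
Reagents that add atoms: tert-butyl hydroperoxide, CC(C)(C)OO
Why: Katsuki–Sharpless asymmetric epoxidation of an (E)-allylic alcohol; the L-tartrate complex delivers oxygen to the face that gives the (2S,3S)-epoxide, which fixes the future C6′ (before its single inversion).

Step 2
Reactants: 2 [(2S,3S)-3-methyl-3-(4-methylpent-3-en-1-yl)oxiran-2-yl]methanol
Product: 3 (3S)-3,7-dimethyloct-6-ene-1,3-diol
Conditions: Red-Al, THF, 0 °C
Reagents that add atoms: none
Why: Alkoxide-directed hydride opening of a 2,3-epoxy alcohol at C2 (1,3-diol formation); the tertiary C–O bond is not touched, so its configuration is kept.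

Step 3
Reactants: 3 (3S)-3,7-dimethyloct-6-ene-1,3-diol
Product: 5 (2S)-2-methyl-2-(4-methylpent-3-en-1-yl)oxetane, via primary tosylate 4 (not isolated)
Conditions: TsCl, Et3N, DMAP (cat.), CH2Cl2, 0 °C; then KOt-Bu, THF, 0 °C → rt
Reagents that add atoms: none
Why: Selective sulfonylation of the primary hydroxyl, then 4-exo-tet Williamson closure by the tertiary alkoxide; the stereocentre keeps its C–O bond.

Step 4
Reactants: 5 (2S)-2-methyl-2-(4-methylpent-3-en-1-yl)oxetane
Product: 6 3-[(2S)-2-methyloxetan-2-yl]propanal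
Conditions: O3, CH2Cl2, −78 °C; then Me2S
Reagents that add atoms: ozone, [O-][O+]=O
Why: Ozonolysis of the only C=C bond with reductive work-up; the oxetane is inert to ozone.

Step 5
Reactants: 6 3-[(2S)-2-methyloxetan-2-yl]propanal; 7 (Z)-crotylboronic acid pinacol ester
Product: 8 (3S,4S)-3-methyl-6-[(2S)-2-methyloxetan-2-yl]hex-1-en-4-ol
Conditions: (R)-TRIP phosphoric acid (5 mol%), toluene, −30 °C
Reagents that add atoms: none
Why: Chiral phosphoric acid-catalysed crotylboration through a closed chair transition state: the (Z)-crotyl unit gives the syn pair and the catalyst selects the aldehyde face (C2′ and C3′); any minor isomer becomes a ring diastereomer at 11 and should be removable there.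

Step 6
Reactants: 8 (3S,4S)-3-methyl-6-[(2S)-2-methyloxetan-2-yl]hex-1-en-4-ol
Product: 9 (3S,4S)-3-methyl-6-[(2S)-2-methyloxetan-2-yl]hex-1-en-4-yl methanesulfonate
Conditions: MsCl, Et3N, CH2Cl2, 0 °C
Reagents that add atoms: methanesulfonyl chloride, CS(=O)(=O)Cl
Why: Standard sulfonylation; it activates C3′ for displacement with inversion and involves no bond to a stereocentre.

Step 7
Reactants: 9 (3S,4S)-3-methyl-6-[(2S)-2-methyloxetan-2-yl]hex-1-en-4-yl methanesulfonate
Product: 11 2-[(3R,6R)-6-[(2S)-but-3-en-2-yl]-3-methyl-1,2-dioxan-3-yl]ethan-1-ol, via hydroperoxy mesylate 10 (not isolated)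
Conditions: H2O2 (anhydrous, Et2O), TMSOTf (0.2 equiv), −78 → 0 °C; aqueous wash; then KOt-Bu, 18-crown-6, THF, −20 → 0 °C
Reagents that add atoms: hydrogen peroxide, OO
Why: Lewis-acid perhydrolysis of a 2,2-disubstituted oxetane at its tertiary carbon with inversion (known for this ring class) sets C6′ and frees the C8′ hydroxyl; the more acidic hydroperoxide is then deprotonated selectively and displaces the mesylate 6-exo-tet with inversion at C3′ (intramolecular hydroperoxide alkylation), so both peroxide C–O bonds come from stereospecific substitutions.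

Step 8
Reactants: 11 2-[(3R,6R)-6-[(2S)-but-3-en-2-yl]-3-methyl-1,2-dioxan-3-yl]ethan-1-ol
Product: 12 methyl (2R)-2-[(3R,6R)-6-(2-hydroxyethyl)-6-methyl-1,2-dioxan-3-yl]propanoate
Conditions: O3, NaOH/MeOH (2.5 M), CH2Cl2, −78 °C
Reagents that add atoms: ozone, [O-][O+]=O; methanol, CO
Why: Ozonolysis in methanolic base converts the vinyl group directly into the methyl ester; it is the only alkene present, the dialkyl peroxide is inert to ozone, and C2′ is not enolised at −78 °C.

Step 9
Reactants: 12 methyl (2R)-2-[(3R,6R)-6-(2-hydroxyethyl)-6-methyl-1,2-dioxan-3-yl]propanoate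
Product: 13 methyl (2R)-2-[(3R,6R)-6-(2-iodoethyl)-6-methyl-1,2-dioxan-3-yl]propanoate
Conditions: I2, PPh3, imidazole, CH2Cl2, 0 °C (phosphine and iodine premixed)
Reagents that add atoms: iodine, II
Why: Appel-type iodination of the primary alcohol; the phosphine is consumed by iodine before it can attack the hindered dialkyl peroxide.

Step 10
Reactants: 13 methyl (2R)-2-[(3R,6R)-6-(2-iodoethyl)-6-methyl-1,2-dioxan-3-yl]propanoate; 14 tert-butyl 4-(diethoxyphosphoryl)-3-oxobutanoate
Product: 15 tert-butyl 4-(diethoxyphosphoryl)-2-{2-[(3S,6R)-6-[(2R)-1-methoxy-1-oxopropan-2-yl]-3-methyl-1,2-dioxan-3-yl]ethyl}-3-oxobutanoate (both epimers at the new carbon)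
Conditions: Cs2CO3, DMF, rt
Reagents that add atoms: none
Why: C-alkylation of the most acidic carbon of a β-keto ester (between ketone and ester) by a primary iodide; carbonate is too weak to enolise the methyl ester or to trigger base cleavage of the peroxide; the new centre is removed in step 11.

Step 11
Reactants: 15 tert-butyl 4-(diethoxyphosphoryl)-2-{2-[(3S,6R)-6-[(2R)-1-methoxy-1-oxopropan-2-yl]-3-methyl-1,2-dioxan-3-yl]ethyl}-3-oxobutanoate
Product: 17 methyl (2R)-2-[(3R,6S)-6-[5-(diethoxyphosphoryl)-4-oxopentyl]-6-methyl-1,2-dioxan-3-yl]propanoate, via β-keto acid 16 (not isolated)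
Conditions: TFA/CH2Cl2 (1:4), 0 °C → rt; then toluene, 70 °C
Reagents that add atoms: none
Why: Acidolysis of the tert-butyl ester and thermal decarboxylation of the β-keto acid give the β-ketophosphonate; the methyl ester and the dialkyl peroxide are stable to TFA at room temperature.

Step 12
Reactants: 18 3-bromobut-3-en-1-ol
Product: 19 3-bromobut-3-enal
Conditions: Dess–Martin periodinane, CH2Cl2, 0 °C; used at once
Reagents that add atoms: none
Why: Dess–Martin oxidation under near-neutral conditions keeps the β,γ-double bond out of conjugation.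

Step 13
Reactants: 17 methyl (2R)-2-[(3R,6S)-6-[5-(diethoxyphosphoryl)-4-oxopentyl]-6-methyl-1,2-dioxan-3-yl]propanoate; 19 3-bromobut-3-enal
Product: 20 methyl (2R)-2-[(3R,6S)-6-[(5E)-8-bromo-4-oxonona-5,8-dien-1-yl]-6-methyl-1,2-dioxan-3-yl]propanoate
Conditions: LiCl, i-Pr2NEt, MeCN, rt
Reagents that add atoms: none
Why: Horner–Wadsworth–Emmons olefination under Masamune–Roush conditions gives the (E)-enone; the mild amine base avoids isomerisation of the skipped diene and retro-oxa-Michael opening of the dioxane.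

Step 14
Reactants: 20 methyl (2R)-2-[(3R,6S)-6-[(5E)-8-bromo-4-oxonona-5,8-dien-1-yl]-6-methyl-1,2-dioxan-3-yl]propanoate
Product: 21 methyl (2R)-2-[(3R,6S)-6-[(3Z,5E)-8-bromo-4-{[tri(propan-2-yl)silyl]oxy}nona-3,5,8-trien-1-yl]-6-methyl-1,2-dioxan-3-yl]propanoate
Conditions: TIPSOTf, Et3N, CH2Cl2, −78 → 0 °C
Reagents that add atoms: triisopropylsilyl trifluoromethanesulfonate, CC(C)[Si](C(C)C)(C(C)C)OS(=O)(=O)C(F)(F)F
Why: Soft enolisation of the enone at the α′-methylene (C3) gives the cross-conjugated 2-silyloxy diene; the (Z)-enol ether expected under these conditions places the C8′ chain "outside", as the cycloaddition needs.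

Step 15
Reactants: 21 methyl (2R)-2-[(3R,6S)-6-[(3Z,5E)-8-bromo-4-{[tri(propan-2-yl)silyl]oxy}nona-3,5,8-trien-1-yl]-6-methyl-1,2-dioxan-3-yl]propanoate; 22 3-methylbut-2-enal
Product: 23 methyl (2R)-2-[(3R,6S)-6-{2-[(1S,4S,5S)-4-(2-bromoprop-2-en-1-yl)-5-formyl-6,6-dimethyl-2-{[tri(propan-2-yl)silyl]oxy}cyclohex-2-en-1-yl]ethyl}-6-methyl-1,2-dioxan-3-yl]propanoate
Conditions: o-tolyl-oxazaborolidinium triflimide (20 mol%, enantiomer as required for 23), 22 (3 equiv), CH2Cl2, −78 → −40 °C
Reagents that add atoms: none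
Why: The boron Lewis acid binds the formyl oxygen of s-trans 22 and a concerted, asynchronous [4+2] follows in which C3–C4 bonding runs ahead of C4a–C8a. The closest known reactions are oxazaborolidinium-catalysed cycloadditions of 2-silyloxy dienes with α,β-enals and Lewis-acid cycloadditions of hindered silyloxy dienes with β,β-disubstituted enones that create quaternary carbons. Ring B is closed by an intermolecular suprafacial cycloaddition, both σ bonds in one event. Regiochemistry comes from the silyloxy group: C3, the enol-ether β-carbon, is the nucleophilic terminus and bonds to the β-carbon C4, giving the 1,4 relation of C2–O and C4a–CHO. C3 and C8a are set by the (3Z,5E) geometry, both substituents outside, hence H3 and H8a cis. C4a is set by the endo orientation of the formyl group, which makes it cis to both, so the all-cis triad results. The absolute sense comes from the catalyst, which leaves the Cα-Si face of the enal open; the remote dioxane centres play no part. The step needs [4+2] over 1,2-addition to the aldehyde, which the bulky silyl group and a boron catalyst that cannot transfer silicon should secure, and endo over exo, where one C4 methyl is endo in either mode so the formyl preference decides.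

Step 16
Reactants: 23 methyl (2R)-2-[(3R,6S)-6-{2-[(1S,4S,5S)-4-(2-bromoprop-2-en-1-yl)-5-formyl-6,6-dimethyl-2-{[tri(propan-2-yl)silyl]oxy}cyclohex-2-en-1-yl]ethyl}-6-methyl-1,2-dioxan-3-yl]propanoate
Product: 24 methyl (2R)-2-[(3R,6S)-6-{2-[(1S,4R,5S)-4-(2-bromoprop-2-en-1-yl)-5-ethenyl-6,6-dimethyl-2-{[tri(propan-2-yl)silyl]oxy}cyclohex-2-en-1-yl]ethyl}-6-methyl-1,2-dioxan-3-yl]propanoate
Conditions: Ph3PCH3Br, KHMDS, THF, −78 → 0 °C (1.1 equiv ylide)
Reagents that add atoms: methyltriphenylphosphonium bromide, C[P+](c1ccccc1)(c1ccccc1)c1ccccc1.[Br-]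
Why: Wittig methylenation of the aldehyde, which consumes the ylide at low temperature faster than the ylide can deprotonate the ester or attack the O–O bond; C4a should not epimerise under these conditions.

Step 17
Reactants: 24 methyl (2R)-2-[(3R,6S)-6-{2-[(1S,4R,5S)-4-(2-bromoprop-2-en-1-yl)-5-ethenyl-6,6-dimethyl-2-{[tri(propan-2-yl)silyl]oxy}cyclohex-2-en-1-yl]ethyl}-6-methyl-1,2-dioxan-3-yl]propanoate
Product: 26 methyl (2R)-2-[(3R,6S)-6-{2-[(2S,4aR,8aS)-1,1-dimethyl-6-methylidene-3-{[tri(propan-2-yl)silyl]oxy}-1,2,4a,5,6,7,8,8a-octahydronaphthalen-2-yl]ethyl}-6-methyl-1,2-dioxan-3-yl]propanoate, via alkylborane 25 (not isolated)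
Conditions: 9-BBN-H (1.1 equiv), THF, 0 °C → rt; then PdCl2(dppf) (10 mol%), AsPh3, Cs2CO3, DMF/H2O, rt
Reagents that add atoms: none
Why: 9-BBN hydroborates the monosubstituted vinyl group far faster than the vinyl bromide or the trisubstituted enol ether; intramolecular B-alkyl Suzuki–Miyaura coupling then closes the six-membered ring A and forms the C7 methylidene directly, and the cis fusion follows from the cis substituents set in step 15.

Step 18
Reactants: 26 methyl (2R)-2-[(3R,6S)-6-{2-[(2S,4aR,8aS)-1,1-dimethyl-6-methylidene-3-{[tri(propan-2-yl)silyl]oxy}-1,2,4a,5,6,7,8,8a-octahydronaphthalen-2-yl]ethyl}-6-methyl-1,2-dioxan-3-yl]propanoate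
Product: 27 methyl (2R)-2-[(3R,6S)-6-{2-[(2S,4aS,8aS)-1,1-dimethyl-6-methylidene-3-oxodecahydronaphthalen-2-yl]ethyl}-6-methyl-1,2-dioxan-3-yl]propanoate
Conditions: HF·pyridine, pyridine/THF, 0 °C
Reagents that add atoms: none
Why: Fluoride cleavage of the silyl enol ether with protonation at C1, which is not a stereocentre; the buffered medium should not enolise the ketone towards the hindered C3.

Step 19
Reactants: 27 methyl (2R)-2-[(3R,6S)-6-{2-[(2S,4aS,8aS)-1,1-dimethyl-6-methylidene-3-oxodecahydronaphthalen-2-yl]ethyl}-6-methyl-1,2-dioxan-3-yl]propanoate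
Product: 29 methyl (2R)-2-[(3R,6S)-6-{2-[(2R,4aS,8aS)-1,1-dimethyl-3,6-dimethylidenedecahydronaphthalen-2-yl]ethyl}-6-methyl-1,2-dioxan-3-yl]propanoate, via β-hydroxysilane 28 (not isolated)
Conditions: Me3SiCH2Li, CeCl3, THF, −78 °C; then aq HF (5%), MeCN, 0 °C
Reagents that add atoms: (trimethylsilyl)methyllithium, [Li]C[Si](C)(C)C
Why: Peterson olefination: the weakly basic organocerium reagent adds to the ketone at −78 °C faster than to the ester and without enolisation, and acid-induced anti-elimination of the β-hydroxysilane gives the exocyclic alkene, so the kinetically set C3 is never exposed to an enolate.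

Step 20
Reactants: 29 methyl (2R)-2-[(3R,6S)-6-{2-[(2R,4aS,8aS)-1,1-dimethyl-3,6-dimethylidenedecahydronaphthalen-2-yl]ethyl}-6-methyl-1,2-dioxan-3-yl]propanoate
Product: 30 (2R)-2-[(3R,6S)-6-{2-[(2R,4aS,8aS)-1,1-dimethyl-3,6-dimethylidenedecahydronaphthalen-2-yl]ethyl}-6-methyl-1,2-dioxan-3-yl]propanoic acid (CNP0363961.1)
Conditions: LiOH, THF/H2O (3:1), 0 °C → rt; then aq HCl to pH 3
Reagents that add atoms: lithium hydroxide, [Li+].[OH-]
Why: Saponification of the methyl ester; the carboxylate formed protects C2′ from further deprotonation and the dialkyl peroxide is stable to aqueous hydroxide at this temperature.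

## Compound list

1 | geraniol, (2E)-3,7-dimethylocta-2,6-dien-1-ol | CC(C)=CCC/C(C)=C/CO | starting material
2 | [(2S,3S)-3-methyl-3-(4-methylpent-3-en-1-yl)oxiran-2-yl]methanol | OC[C@@H]1O[C@@]1(C)CCC=C(C)C | intermediate
3 | (3S)-3,7-dimethyloct-6-ene-1,3-diol | OCC[C@@](C)(O)CCC=C(C)C | intermediate
4 | (3S)-3-hydroxy-3,7-dimethyloct-6-en-1-yl 4-methylbenzenesulfonate | Cc1ccc(cc1)S(=O)(=O)OCC[C@@](C)(O)CCC=C(C)C | intermediate (not isolated)
5 | (2S)-2-methyl-2-(4-methylpent-3-en-1-yl)oxetane | O1CC[C@]1(C)CCC=C(C)C | intermediate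
6 | 3-[(2S)-2-methyloxetan-2-yl]propanal | O=CCC[C@@]1(C)CCO1 | intermediate
7 | 2-[(2Z)-but-2-en-1-yl]-4,4,5,5-tetramethyl-1,3,2-dioxaborolane | C/C=C\CB1OC(C)(C)C(C)(C)O1 | starting material
8 | (3S,4S)-3-methyl-6-[(2S)-2-methyloxetan-2-yl]hex-1-en-4-ol | C=C[C@H](C)[C@@H](O)CC[C@@]1(C)CCO1 | intermediate
9 | (3S,4S)-3-methyl-6-[(2S)-2-methyloxetan-2-yl]hex-1-en-4-yl methanesulfonate | C=C[C@H](C)[C@@H](OS(C)(=O)=O)CC[C@@]1(C)CCO1 | intermediate
10 | (3S,4S,7R)-7-hydroperoxy-9-hydroxy-3,7-dimethylnon-1-en-4-yl methanesulfonate | C=C[C@H](C)[C@@H](OS(C)(=O)=O)CC[C@@](C)(OO)CCO | intermediate (not isolated)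
11 | 2-[(3R,6R)-6-[(2S)-but-3-en-2-yl]-3-methyl-1,2-dioxan-3-yl]ethan-1-ol | OCC[C@@]1(C)CC[C@H]([C@@H](C)C=C)OO1 | intermediate
12 | methyl (2R)-2-[(3R,6R)-6-(2-hydroxyethyl)-6-methyl-1,2-dioxan-3-yl]propanoate | OCC[C@@]1(C)CC[C@H]([C@@H](C)C(=O)OC)OO1 | intermediate
13 | methyl (2R)-2-[(3R,6R)-6-(2-iodoethyl)-6-methyl-1,2-dioxan-3-yl]propanoate | ICC[C@@]1(C)CC[C@H]([C@@H](C)C(=O)OC)OO1 | intermediate
14 | tert-butyl 4-(diethoxyphosphoryl)-3-oxobutanoate | CCOP(=O)(OCC)CC(=O)CC(=O)OC(C)(C)C | starting material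
15 | tert-butyl 4-(diethoxyphosphoryl)-2-{2-[(3S,6R)-6-[(2R)-1-methoxy-1-oxopropan-2-yl]-3-methyl-1,2-dioxan-3-yl]ethyl}-3-oxobutanoate (epimers at C2 of the butanoate) | CCOP(=O)(OCC)CC(=O)C(CC[C@@]1(C)CC[C@H]([C@@H](C)C(=O)OC)OO1)C(=O)OC(C)(C)C | intermediate
16 | 4-(diethoxyphosphoryl)-2-{2-[(3S,6R)-6-[(2R)-1-methoxy-1-oxopropan-2-yl]-3-methyl-1,2-dioxan-3-yl]ethyl}-3-oxobutanoic acid | CCOP(=O)(OCC)CC(=O)C(CC[C@@]1(C)CC[C@H]([C@@H](C)C(=O)OC)OO1)C(=O)O | intermediate (not isolated)
17 | methyl (2R)-2-[(3R,6S)-6-[5-(diethoxyphosphoryl)-4-oxopentyl]-6-methyl-1,2-dioxan-3-yl]propanoate | CCOP(=O)(OCC)CC(=O)CCC[C@@]1(C)CC[C@H]([C@@H](C)C(=O)OC)OO1 | intermediate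
18 | 3-bromobut-3-en-1-ol | C=C(Br)CCO | starting material
19 | 3-bromobut-3-enal | C=C(Br)CC=O | intermediate
20 | methyl (2R)-2-[(3R,6S)-6-[(5E)-8-bromo-4-oxonona-5,8-dien-1-yl]-6-methyl-1,2-dioxan-3-yl]propanoate | C=C(Br)C/C=C/C(=O)CCC[C@@]1(C)CC[C@H]([C@@H](C)C(=O)OC)OO1 | intermediate
21 | methyl (2R)-2-[(3R,6S)-6-[(3Z,5E)-8-bromo-4-{[tri(propan-2-yl)silyl]oxy}nona-3,5,8-trien-1-yl]-6-methyl-1,2-dioxan-3-yl]propanoate | C=C(Br)C/C=C/C(O[Si](C(C)C)(C(C)C)C(C)C)=C/CC[C@@]1(C)CC[C@H]([C@@H](C)C(=O)OC)OO1 | intermediate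
22 | 3-methylbut-2-enal | CC(C)=CC=O | starting material
23 | methyl (2R)-2-[(3R,6S)-6-{2-[(1S,4S,5S)-4-(2-bromoprop-2-en-1-yl)-5-formyl-6,6-dimethyl-2-{[tri(propan-2-yl)silyl]oxy}cyclohex-2-en-1-yl]ethyl}-6-methyl-1,2-dioxan-3-yl]propanoate | O=C[C@H]1[C@@H](CC(Br)=C)C=C(O[Si](C(C)C)(C(C)C)C(C)C)[C@@H](CC[C@@]2(C)CC[C@H]([C@@H](C)C(=O)OC)OO2)C1(C)C | intermediate
24 | methyl (2R)-2-[(3R,6S)-6-{2-[(1S,4R,5S)-4-(2-bromoprop-2-en-1-yl)-5-ethenyl-6,6-dimethyl-2-{[tri(propan-2-yl)silyl]oxy}cyclohex-2-en-1-yl]ethyl}-6-methyl-1,2-dioxan-3-yl]propanoate | C=C[C@H]1[C@@H](CC(Br)=C)C=C(O[Si](C(C)C)(C(C)C)C(C)C)[C@@H](CC[C@@]2(C)CC[C@H]([C@@H](C)C(=O)OC)OO2)C1(C)C | intermediate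
25 | methyl (2R)-2-[(3R,6S)-6-{2-[(1S,4R,5S)-5-[2-(9-borabicyclo[3.3.1]nonan-9-yl)ethyl]-4-(2-bromoprop-2-en-1-yl)-6,6-dimethyl-2-{[tri(propan-2-yl)silyl]oxy}cyclohex-2-en-1-yl]ethyl}-6-methyl-1,2-dioxan-3-yl]propanoate | B1(CC[C@H]2[C@@H](CC(Br)=C)C=C(O[Si](C(C)C)(C(C)C)C(C)C)[C@@H](CC[C@@]3(C)CC[C@H]([C@@H](C)C(=O)OC)OO3)C2(C)C)C2CCCC1CCC2 | intermediate (not isolated)
26 | methyl (2R)-2-[(3R,6S)-6-{2-[(2S,4aR,8aS)-1,1-dimethyl-6-methylidene-3-{[tri(propan-2-yl)silyl]oxy}-1,2,4a,5,6,7,8,8a-octahydronaphthalen-2-yl]ethyl}-6-methyl-1,2-dioxan-3-yl]propanoate | C=C1CC[C@H]2[C@@H](C1)C=C(O[Si](C(C)C)(C(C)C)C(C)C)[C@@H](CC[C@@]3(C)CC[C@H]([C@@H](C)C(=O)OC)OO3)C2(C)C | intermediate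
27 | methyl (2R)-2-[(3R,6S)-6-{2-[(2S,4aS,8aS)-1,1-dimethyl-6-methylidene-3-oxodecahydronaphthalen-2-yl]ethyl}-6-methyl-1,2-dioxan-3-yl]propanoate | C=C1CC[C@H]2[C@@H](C1)CC(=O)[C@@H](CC[C@@]3(C)CC[C@H]([C@@H](C)C(=O)OC)OO3)C2(C)C | intermediate
28 | methyl (2R)-2-[(3R,6S)-6-{2-[(2S,4aS,8aS)-3-hydroxy-1,1-dimethyl-6-methylidene-3-[(trimethylsilyl)methyl]decahydronaphthalen-2-yl]ethyl}-6-methyl-1,2-dioxan-3-yl]propanoate (epimers at the carbinol) | C=C1CC[C@H]2[C@@H](C1)CC(O)(C[Si](C)(C)C)[C@@H](CC[C@@]3(C)CC[C@H]([C@@H](C)C(=O)OC)OO3)C2(C)C | intermediate (not isolated)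
29 | methyl (2R)-2-[(3R,6S)-6-{2-[(2R,4aS,8aS)-1,1-dimethyl-3,6-dimethylidenedecahydronaphthalen-2-yl]ethyl}-6-methyl-1,2-dioxan-3-yl]propanoate | C=C1CC[C@H]2[C@@H](C1)CC(=C)[C@@H](CC[C@@]3(C)CC[C@H]([C@@H](C)C(=O)OC)OO3)C2(C)C | intermediate
30 | (2R)-2-[(3R,6S)-6-{2-[(2R,4aS,8aS)-1,1-dimethyl-3,6-dimethylidenedecahydronaphthalen-2-yl]ethyl}-6-methyl-1,2-dioxan-3-yl]propanoic acid | C=C1CC[C@H]2[C@@H](C1)CC(=C)[C@@H](CC[C@@]1(C)CC[C@H]([C@@H](C)C(=O)O)OO1)C2(C)C | target

## Step count and risk

Total step count: 20. Longest linear sequence: 19 steps (steps 1–11 and 13–20, geraniol 1 to 30); step 12 is a one-step side branch.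

Least certain steps:

**Step 15 (key step).** Three processes can go wrong. The enol-ether terminus may add 1,2 to the formyl carbon (open-chain Mukaiyama aldol) instead of entering the cycloaddition. The rate may be low because the first bond is formed at a quaternary carbon. Endo and facial selectivity may erode because a β-methyl group is forced under the diene in both orientations and the catalyst has little precedent with β,β-disubstituted enals. The fallback sets out from 21 and replaces catalyst control by auxiliary control with a chelating imide dienophile, which cannot undergo 1,2-addition. The acyl oxazolidinone (4S)-4-benzyl-3-(3-methylbut-2-enoyl)-1,3-oxazolidin-2-one F1 (from the lithiated oxazolidinone and 3-methylbut-2-enoyl chloride) is combined with 21 under Et2AlCl. The chelated s-cis imide exposes the same Cα-Si face and should give the imide cycloadduct F2. Chemoselective LiBH4 reduction of the imide in the presence of the methyl ester gives the primary alcohol F3, and Dess–Martin oxidation brings the sequence back to 23.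

**Step 7.** The secondary mesylate may undergo E2 elimination under the base. Configuration at C6′ may leak if the oxetane opens through a free tertiary cation. The C8′ alkoxide may compete as nucleophile. The fallback sets out from 6 and closes the ring by conjugate addition instead of substitution. Wittig olefination with methyl 2-(triphenylphosphoranylidene)propanoate gives methyl (2E)-2-methyl-5-[(2S)-2-methyloxetan-2-yl]pent-2-enoate F4. The same perhydrolysis gives methyl (2E,6R)-6-hydroperoxy-8-hydroxy-2,6-dimethyloct-2-enoate F5. Et2NH in CF3CH2OH then effects the 6-exo oxa-Michael closure and returns to 12, with C3′/C2′ now set under substrate control from C6′ and the isomers separated at that stage.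

**Step 17.** The borane or Pd(0) may reduce the O–O bond. The silyl enol ether may be hydroborated. Protodeboronation may compete with the coupling. The fallback sets out from 24 and forms the C6–C7 bond by a reductive coupling of two electrophiles. Hydroboration with oxidative work-up (NaBO3) gives the primary alcohol F6. Iodination (I2, PPh3, imidazole) gives the primary iodide F7. An intramolecular nickel-catalysed cross-electrophile coupling of the alkyl iodide with the vinyl bromide (NiCl2·glyme, 4,4′-di-tert-butylbipyridine, Mn, DMA) returns to 26.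

**Step 19.** The organometallic may add to the methyl ester. Addition to the hindered ketone may be slow. During the acidic elimination the exocyclic double bonds may migrate into the rings or C3 may epimerise. The fallback sets out from 27 and changes both the order and the olefination. Saponification (LiOH, 0 °C) gives the keto acid (2R)-2-[(3R,6S)-6-{2-[(2S,4aS,8aS)-1,1-dimethyl-6-methylidene-3-oxodecahydronaphthalen-2-yl]ethyl}-6-methyl-1,2-dioxan-3-yl]propanoic acid F8. Its carboxylate is then methylenated with Ph3P=CH2 (3 equiv, THF, 0 °C), which leads directly to 30.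

## Further compounds

F1 | step 15 | (4S)-4-benzyl-3-(3-methylbut-2-enoyl)-1,3-oxazolidin-2-one | CC(C)=CC(=O)N1[C@@H](Cc2ccccc2)COC1=O
F2 | step 15 | methyl (2R)-2-[(3R,6S)-6-{2-[(1S,4S,5S)-5-{[(4S)-4-benzyl-2-oxo-1,3-oxazolidin-3-yl]carbonyl}-4-(2-bromoprop-2-en-1-yl)-6,6-dimethyl-2-{[tri(propan-2-yl)silyl]oxy}cyclohex-2-en-1-yl]ethyl}-6-methyl-1,2-dioxan-3-yl]propanoate | O=C1OC[C@H](Cc2ccccc2)N1C(=O)[C@H]1[C@@H](CC(Br)=C)C=C(O[Si](C(C)C)(C(C)C)C(C)C)[C@@H](CC[C@@]2(C)CC[C@H]([C@@H](C)C(=O)OC)OO2)C1(C)C
F3 | step 15 | methyl (2R)-2-[(3R,6S)-6-{2-[(1S,4R,5S)-4-(2-bromoprop-2-en-1-yl)-5-(hydroxymethyl)-6,6-dimethyl-2-{[tri(propan-2-yl)silyl]oxy}cyclohex-2-en-1-yl]ethyl}-6-methyl-1,2-dioxan-3-yl]propanoate | OC[C@H]1[C@@H](CC(Br)=C)C=C(O[Si](C(C)C)(C(C)C)C(C)C)[C@@H](CC[C@@]2(C)CC[C@H]([C@@H](C)C(=O)OC)OO2)C1(C)C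
F4 | step 7 | methyl (2E)-2-methyl-5-[(2S)-2-methyloxetan-2-yl]pent-2-enoate | COC(=O)/C(C)=C/CC[C@@]1(C)CCO1
F5 | step 7 | methyl (2E,6R)-6-hydroperoxy-8-hydroxy-2,6-dimethyloct-2-enoate | COC(=O)/C(C)=C/CC[C@@](C)(OO)CCO
F6 | step 17 | methyl (2R)-2-[(3R,6S)-6-{2-[(1S,4R,5S)-4-(2-bromoprop-2-en-1-yl)-5-(2-hydroxyethyl)-6,6-dimethyl-2-{[tri(propan-2-yl)silyl]oxy}cyclohex-2-en-1-yl]ethyl}-6-methyl-1,2-dioxan-3-yl]propanoate | OCC[C@H]1[C@@H](CC(Br)=C)C=C(O[Si](C(C)C)(C(C)C)C(C)C)[C@@H](CC[C@@]2(C)CC[C@H]([C@@H](C)C(=O)OC)OO2)C1(C)C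
F7 | step 17 | methyl (2R)-2-[(3R,6S)-6-{2-[(1S,4R,5S)-4-(2-bromoprop-2-en-1-yl)-5-(2-iodoethyl)-6,6-dimethyl-2-{[tri(propan-2-yl)silyl]oxy}cyclohex-2-en-1-yl]ethyl}-6-methyl-1,2-dioxan-3-yl]propanoate | ICC[C@H]1[C@@H](CC(Br)=C)C=C(O[Si](C(C)C)(C(C)C)C(C)C)[C@@H](CC[C@@]2(C)CC[C@H]([C@@H](C)C(=O)OC)OO2)C1(C)C
F8 | step 19 | (2R)-2-[(3R,6S)-6-{2-[(2S,4aS,8aS)-1,1-dimethyl-6-methylidene-3-oxodecahydronaphthalen-2-yl]ethyl}-6-methyl-1,2-dioxan-3-yl]propanoic acid | C=C1CC[C@H]2[C@@H](C1)CC(=O)[C@@H](CC[C@@]3(C)CC[C@H]([C@@H](C)C(=O)O)OO3)C2(C)C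
A1 | alternative 1 | methyl (2E)-8-[(2S,4aS,8aS)-1,1-dimethyl-3,6-dioxodecahydronaphthalen-2-yl]-2-methyl-6-methylideneoct-2-enoate | O=C1CC[C@H]2[C@@H](C1)CC(=O)[C@@H](CCC(=C)CC/C=C(\C)C(=O)OC)C2(C)C
A2 | alternative 2 | methyl (2R)-2-[(3R,6S)-6-methyl-6-[(3Z,6E)-13-methyl-9-oxo-4-[(trimethylsilyl)methyl]tetradeca-3,6,12-trien-1-yl]-1,2-dioxan-3-yl]propanoate | CC(C)=CCCC(=O)/C=C/C/C(C[Si](C)(C)C)=C/CC[C@@]1(C)CC[C@H]([C@@H](C)C(=O)OC)OO1
A3 | alternative 2 | methyl (2R)-2-[(3R,6S)-6-{2-[(2R,4aR,8aS)-1,1-dimethyl-3-methylidene-6-oxodecahydronaphthalen-2-yl]ethyl}-6-methyl-1,2-dioxan-3-yl]propanoate | O=C1CC[C@H]2[C@@H](C1)CC(=C)[C@@H](CC[C@@]3(C)CC[C@H]([C@@H](C)C(=O)OC)OO3)C2(C)C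
A4 | alternative 3 | methyl (2R)-2-[(3R,6S)-6-methyl-6-[(3Z,5E)-13-methyl-8-methylidene-10-oxo-4-{[tri(propan-2-yl)silyl]oxy}tetradeca-3,5,12-trien-1-yl]-1,2-dioxan-3-yl]propanoate | CC(C)=CC(=O)CC(=C)C/C=C/C(O[Si](C(C)C)(C(C)C)C(C)C)=C/CC[C@@]1(C)CC[C@H]([C@@H](C)C(=O)OC)OO1
A5 | alternative 3 | methyl (2R)-2-[(3R,6S)-6-{2-[(2S,4aS,8aS)-1,1-dimethyl-6-methylidene-8-oxo-3-{[tri(propan-2-yl)silyl]oxy}-1,2,4a,5,6,7,8,8a-octahydronaphthalen-2-yl]ethyl}-6-methyl-1,2-dioxan-3-yl]propanoate | C=C1CC(=O)[C@H]2[C@@H](C1)C=C(O[Si](C(C)C)(C(C)C)C(C)C)[C@@H](CC[C@@]3(C)CC[C@H]([C@@H](C)C(=O)OC)OO3)C2(C)C
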